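All runs are simulated with constants of no real substance; noise was put on by code.

It is impossible for a flask to hold more exchanges per starting complex than the equivalents e of incoming ligand charged, and the west readings reach that ceiling within their scatter: at 30.0 h they count 1.21 exchanges against e = 1.20.

all flasks: starting complex 0.020 M
- west: incoming ligand 0.024 M; run made earlier
- east: incoming ligand 0.052 M; run made earlier
- Tuesday's: incoming ligand 0.0180 M; time 30 h
- Saturday's: incoming ligand 0.0450 M; time 30 h

| run | time / h | starting complex / % | complex with three exchanged / % | complex with two exchanged / % | complex with one exchanged / % |
|---|---|---|---|---|---|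
| west | 5.00 | 51.0 | 2.9 | 20.5 | 25.2 |
| west | 10.0 | 40.3 | 7.1 | 27.0 | 24.4 |
| west | 15.0 | 36.0 | 10.0 | 30.7 | 23.3 |
| west | 20.0 | 34.5 | 9.8 | 32.3 | 24.1 |
| west | 25.0 | 34.0 | 9.9 | 31.9 | 22.6 |
| west | 30.0 | 34.9 | 11.2 | 32.2 | 23.5 |
| east | 2.50 | 40.1 | 7.8 | 27.8 | 24.4 |
| east | 4.00 | 27.6 | 15.7 | 36.8 | 21.2 |
| east | 6.00 | 18.0 | 23.9 | 39.5 | 17.1 |
| east | 10.0 | 11.6 | 36.4 | 39.9 | 12.1 |
| east | 20.0 | 5.9 | 53.5 | 34.5 | 8.3 |
| east | 30.0 | 5.0 | 60.0 | 30.4 | 4.4 |

(readings scatter by 0.5 percentage points)

- which of these there is most of at the end, counted by the starting complex in it, Tuesday's (starting complex / complex with one exchanged / complex with two exchanged / complex with three exchanged)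
- which of these there is most of at the end, counted by the starting complex in it, Saturday's (starting complex / complex with one exchanged / complex with two exchanged / complex with three exchanged)
- final amount of the leader among these, as a percentage of the starting complex charged, in Tuesday's
- final amount of the leader among these, as a percentage of the starting complex charged, in Saturday's

- on the list of suspects stand: complex with one exchanged + incoming ligand <-> leaving ligand + complex with two exchanged; starting complex + incoming ligand <-> leaving ligand + complex with one exchanged; complex with two exchanged + incoming ligand <-> leaving ligand + complex with three exchanged; leaving ligand -> by-product carried off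

For a count n, two flasks can be solved in the head. In the orderly one, each complex takes its next ligand before any other goes further, so starting complex left is 1 − n, and complex with three exchanged, once n passes 2, is n − 2. In the rushed one, each complex that reacts goes straight to three exchanged, so starting complex left is 1 − n/3 and complex with three exchanged n/3. These two are the bounds of the count, and the real flask lies between them. West's starting complex, 34.9% between nothing and 59.5%, stands 0.587 of the way from the orderly to the rushed end, and this standing is what I carry over, assuming it holds for a similar e. Tuesday's has e = 0.900, which makes incoming ligand the limiting reagent, with ends 10.0% and 70.0%, so I expect 45.2% of starting complex, the leader as in west. East's complex with three exchanged leads and, with 2.45 exchanges counted, stands 0.405 of the way, a standing read on complex with three exchanged and not on starting complex, so Saturday's, taking n as e = 2.25, gives me 45.3% of complex with three exchanged as the leader.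

The forecast says starting complex at 45% for Tuesday's and complex with three exchanged at 46% for Saturday's, on the ground “so that plateau is ligand exhaustion, not equilibrium”.

The flasks give starting complex at 45.3% on Tuesday's and complex with three exchanged at 44.8% on Saturday's.

    complex with one exchanged + incoming ligand ⇌ leaving ligand + complex with two exchanged (K = 0.380, k = 0.00520 /M/s)
    starting complex + incoming ligand ⇌ leaving ligand + complex with one exchanged (K = 1.10, k = 0.00250 /M/s)
    complex with two exchanged + incoming ligand ⇌ leaving ligand + complex with three exchanged (K = 0.860, k = 0.00160 /M/s)
    leaving ligand → by-product carried off (k = 0.00150 /s)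

Tuesday's result stands 0.588 of the way, against the 0.587 carried from west. In Tuesday's, the forward half-life of starting complex is 4.3 h with the charges present, short against 30 h, but 66 d at the end, long against it, with 0.27% of the incoming ligand left against 45% of the starting complex. At 3.60 h in Tuesday's, leaving ligand falls back at 0.026 of the rate at which it goes on. A neighbour of Tuesday's charged with 0.0045 M of incoming ligand, at e = 0.225, ends with 81.3% of starting complex, inside its ends 77.5% and 92.5%, but standing 0.253 of the way against west's 0.587.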